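**Reading time.** At 8.0 min this flask is read, and the reading sets the next run: which change is worth charging?

| flask | J | Q | G | remark | time |
|---|---|---|---|---|---|
| south-west | 0.20 M | 52 mM (held) | 28 mM | the very flask that is asked about, followed so far |  |
| north | 0.10 M | 52 mM (held) | 28 mM | run made earlier |  |
| flask | 0.20 M | 52 mM (held) | 28 mM |  | 8.0 min |

| south-west: time / min | south-west: X / % | north: time / min | north: X / % |
|---|---|---|---|
| 0.333 | 0 | 0.833 | 2.3 |
| 0.667 | 1.7 | 1.50 | 4.7 |
| 1.00 | 2.4 | 2.50 | 8.2 |
| 1.33 | 4.2 | 3.00 | 10.0 |
| 1.50 | 4.4 | 4.00 | 13.5 |
| 2.00 | 6.4 | 5.00 | 18.2 |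
| 2.50 | 8.6 | 6.00 | 21.3 |

(standard deviation of a reading: 0.5 percentage points)

- the numbers in the tables scatter by 0.5 percentage points (one standard deviation)
- at the start none of Q is in solution

- Monday's: doubling the amount of G, all else as stated
- Friday's: doubling the saturation concentration of Q, all else as stated
- Tuesday's: doubling the transfer coefficient of Q, all else as stated

* X at 8.0 min, in percent of the J charged
* the change that raises the amount of X at 8.0 min, in percent of the J charged most ("none" if none brings more than 2 percentage points) (Monday's / Friday's / Tuesday's / none)
* amount of X at 8.0 min, in percent of the J charged, after Tuesday's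

**Fraction left.** I reckon with what is not yet X. At 2.50 min the south-west flask shows 8.6% and the north flask, with half the J, shows 8.2%. These differ by less than the scatter of 0.5 percentage points, so at that time the percentage does not follow the charge of J, as in a pseudo-first-order loss.

**Drain constant.** The last north reading gives 0.0399 min⁻¹ for the drain constant, the natural logarithm of one over the fraction not yet X, divided by the time. In this flask I reckon 27.3% X at 8.0 min. A change that doubled the constant gives 47.2%, a gain of 20 points, more than the 2 points that counts. Both runs hold 28 mM of G and 52 mM of Q, so they do not rank Monday's against Friday's, and I try both.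

**The forecast.** It gives 27% (25% to 29.5%), 27.3% after Tuesday's, and Monday's as best: “Monday's should nearly double the rate, assuming first order in catalyst”.

**The flask.** It gives 26.1% and 28.1% after Tuesday's. The best is Friday's, with 18 points against 15 points for Monday's and 2.1 points for Tuesday's.

    J + Z + G → G + X (k = 0.709 L² mol⁻² s⁻¹)
    X ⇌ D (K = 0.307, k = 0.00717 s⁻¹)
    Q ⇌ Z, rate k3*(csat - [Z]) (kL = 0.0254 s⁻¹)

**Where J went.** Reckoned on the 67% of J left in this flask at 8.0 min, the drain constant is 0.0508 min⁻¹, and D holds 7.36%. In this flask at 8.00 min, each step taken net, X is made 4.14 times faster than it is used up, though the half-life of X by its forward passing into D, 1.6 min, is short against 8.0 min, and the backward turnover of that step stands at 84% of the forward one.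

**Second flask.** For a neighbour flask with 0.0070 M of G, a quarter of this flask's charge, and the constant scaled in proportion, I reckon 7.67% X; the computed neighbour gives 8.14%.

The readings are calculated for an exercise.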